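Read each flask at 20 h, and first count how many substrate half-lives fit before that reading.

| flask | substrate | partner | remark | time |
|---|---|---|---|---|
| beta | 20 mM | 40 mM | run made earlier |  |
| gamma | 20 mM | 20 mM | run made earlier |  |
| epsilon | 20 mM | 80 mM | run made earlier |  |
| delta | 30 mM | 40 mM | run made earlier |  |
| Wednesday's | 20 mM (fed, over 15 h) | 40.0 mM | all else is in the flask from the start; the feed brings no volume worth counting | 20 h |
| Friday's | 20 mM | 40.0 mM (fed, over 15 h) | all else is in the flask from the start; the feed brings no volume worth counting | 20 h |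
| Thursday's | 20 mM | 40.0 mM | everything together at the start | 20 h |
| Sunday's | 20 mM | 40.0 mM (in portions, 4, over 15 h) | first portion at the start, last at 15 h | 20 h |

| run | time / h | mono adduct / % | substrate / % |
|---|---|---|---|
| beta | 0.833 | 9.1 | 89.7 |
| beta | 2.50 | 19.8 | 74.7 |
| beta | 4.00 | 24.2 | 65.0 |
| beta | 6.00 | 28.1 | 56.8 |
| beta | 10.0 | 30.6 | 46.8 |
| beta | 12.0 | 30.6 | 43.4 |
| gamma | 1.33 | 7.8 | 91.8 |
| gamma | 4.00 | 15.1 | 79.4 |
| gamma | 8.00 | 20.6 | 67.9 |
| gamma | 10.0 | 21.8 | 64.2 |
| gamma | 15.0 | 23.9 | 58.7 |
| gamma | 20.0 | 24.9 | 54.4 |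
| epsilon | 3.00 | 30.3 | 52.4 |
| epsilon | 6.00 | 31.5 | 34.6 |
| epsilon | 10.0 | 29.7 | 23.9 |
| epsilon | 12.0 | 28.5 | 21.3 |
| epsilon | 15.0 | 26.8 | 18.4 |
| epsilon | 20.0 | 25.0 | 15.5 |
| delta | 2.00 | 16.4 | 78.9 |
| delta | 5.00 | 26.3 | 62.6 |
| delta | 10.0 | 29.9 | 50.6 |
| delta | 15.0 | 30.3 | 44.6 |
| delta | 20.0 | 30.4 | 41.7 |

(standard deviation of a reading: 0.3 percentage points)

1. the flask with the highest amount of mono adduct, in percent of the substrate charged ("all alike" if they lie within 1.5 percentage points) (Wednesday's / Friday's / Thursday's / Sunday's / all alike)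
2. final mono adduct, as a percentage of the substrate charged, in Wednesday's
3. final mono adduct, as a percentage of the substrate charged, in Friday's
4. final mono adduct, as a percentage of the substrate charged, in Thursday's
5. final mono adduct, as a percentage of the substrate charged, in Sunday's

- what may be going on: substrate + partner -> mono adduct; partner + mono adduct -> bis adduct; partner + bis adduct -> triple product; substrate <-> dormant form; partner -> decomposed reagent

Start from the first beta point: substrate at 89.7% after 0.833 h under 40 mM of partner gives a rate constant k of 0.00326 mM⁻¹ h⁻¹ for substrate + partner. Now define h, the pseudo-first-order half-life of substrate under the whole partner charge, 5.31 h. At a share f of the partner charge, it stretches to h/f.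

Thursday's repeats beta, whose mono adduct reads 30.6% at 10.0 h and 30.6% at 12.0 h, so it is flat after 1.88 counts of h. Between those readings, substrate shows a half-life near 18.4 h, longer than h, a reading that also counts any loss to dormant form.

Now decide the charge. Friday's and Sunday's get their last partner at 15 h, leaving 0.942 counts of h even at the whole charge, fewer than beta needed. Wednesday's gets its last substrate at 15 h, and taking the late half-life of beta as a guide gives that substrate 0.272 half-lives. My reckoning therefore charges everything at the start, with Thursday's first and Wednesday's last.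

The forecast names Friday's, with 25% for Wednesday's, 30.5% for Friday's, 29.5% for Thursday's and 30% for Sunday's, and says “Thursday, Friday and Sunday are nearly tied”. It parts from my reckoning on the top flask.

The flask gives Thursday's: 31.2%, against 28.8% in Friday's, 28.7% in Sunday's and 22.0% in Wednesday's. At 20.0 h, Thursday's makes mono adduct at 0.956 of the rate at which it uses it up. Put h to work on Friday's: from 15.0 h, partner falls from 40.7% to 19.9%, a logarithmic mean share of 29.1%, so substrate at 51.2% should reach 42.3%; it stands at 40.5%.

    substrate + partner → mono adduct (k = 8.87 × 10⁻⁴ M⁻¹ s⁻¹)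
    partner + mono adduct → bis adduct (k = 0.00108 M⁻¹ s⁻¹)
    partner + bis adduct → triple product (k = 8.68 × 10⁻⁴ M⁻¹ s⁻¹)
    substrate ⇌ dormant form (K = 8.30, k = 2.79 × 10⁻⁶ s⁻¹)
    partner → decomposed reagent (k = 2.36 × 10⁻⁵ s⁻¹)

Take Thursday's flask with 24 mM of partner: h becomes 8.85 h, and with partner ending at 5.32%, the mean share of 32.3% leaves 60.3% unreacted. The computed flask holds substrate 50.3% and dormant form 12.9%, together 63.2%, with mono adduct 26.9%.

All runs stem from a simulated flask for substances that don't exist; the scatter is artificial.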